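## Retrosynthetic overview

- The tetrahydrofuran and the α-methylene-γ-lactone are formed together in the last step: a transannular, divalent-palladium carbonylative double cyclisation of a ten-membered allenyl diol (bonds O–C7, C11–C12, C12–O6).
- The ten-membered allenyl carbinol comes from an intramolecular indium propargylation (C7–C8) of an epoxy aldehyde that carries a propargylic chloride.
- The open chain comes from asymmetric alkynylation of an enal (C6–C7), hydroxyl-directed epoxidation (C4/C5), and alkylation of a ketol dianion with a C5 bromo acetal (C2–C3).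
- C10 comes from (S)-lactic acid by allylation of its pivalaldehyde dioxolanone (self-regeneration of the stereocentre).
- Ring order: temporary dioxolanone → epoxide → ten-membered carbocycle → tetrahydrofuran + lactone in one operation.

Assumption: atoms carry germacranolide numbers (C1 ketone, C4/C5 epoxide, C6 lactone carbinol, C7 spiro carbon, C8 tiglate carbinol, C10 methyl-bearing ether carbon, C11–C13 lactone acrylate unit); compounds 9, 15 and 25 are bought.

## Route

Step 1
Reactants: 1 (S)-lactic acid; 2 pivalaldehyde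
Product: 3 (2S,5S)-2-tert-butyl-5-methyl-1,3-dioxolan-4-one
Conditions: TsOH (cat.), H2SO4 (cat.), pentane, reflux, Dean–Stark; recrystallise from pentane at −78 °C
Reagents that add atoms: none
Why: Acid-catalysed acetalisation (Seebach dioxolanone) gives mainly the cis acetal, which crystallises, so the acetal carbon is set relative to the lactate carbon.

Step 2
Reactants: 3 (2S,5S)-2-tert-butyl-5-methyl-1,3-dioxolan-4-one; 4 allyl bromide
Product: 6 (2S,5R)-2-tert-butyl-5-methyl-5-(prop-2-en-1-yl)-1,3-dioxolan-4-one, via lithium enolate 5 (not isolated)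
Conditions: LiN(iPr)2, THF, −78 °C; then 4, −78 → −30 °C
Reagents that add atoms: none
Why: Enolate alkylation with self-regeneration of the stereocentre: allyl bromide enters trans to the tert-butyl group, which gives the quaternary centre that becomes C10 (R).

Step 3
Reactants: 6 (2S,5R)-2-tert-butyl-5-methyl-5-(prop-2-en-1-yl)-1,3-dioxolan-4-one
Product: 8 (3R)-3-hydroxy-3-methylhex-5-en-2-one, via lithium hemiketal alkoxide 7 (not isolated)
Conditions: MeLi (1.05 equiv), Et2O, −78 °C; then H2O
Reagents that add atoms: methyllithium, [Li]C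
Why: Nucleophilic acyl substitution: the tetrahedral alkoxide is stable at −78 °C and collapses on work-up to the methyl ketone and pivalaldehyde without touching the quaternary centre.

Step 4
Reactants: 9 1,1-diethoxy-3-methylbut-2-ene
Product: 10 (2E)-4,4-diethoxy-2-methylbut-2-en-1-ol
Conditions: SeO2 (0.3 equiv), t-BuOOH (2 equiv), CH2Cl2, 0 °C → rt
Reagents that add atoms: tert-butyl hydroperoxide, CC(C)(C)OO (oxygen passed on through SeO2, O=[Se]=O)
Why: SeO2-catalysed allylic oxidation (ene reaction then [2,3] shift) attacks the methyl group trans to the acetal carbon and so fixes the E olefin.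

Step 5
Reactants: 10 (2E)-4,4-diethoxy-2-methylbut-2-en-1-ol
Product: 11 (2E)-4-bromo-1,1-diethoxy-3-methylbut-2-ene
Conditions: CBr4, PPh3, 2,6-lutidine, CH2Cl2, −20 °C
Reagents that add atoms: carbon tetrabromide, BrC(Br)(Br)Br
Why: Appel bromination is an SN2 reaction at the primary allylic carbon, keeps the olefin geometry, and the buffer protects the acetal.

Step 6
Reactants: 8 (3R)-3-hydroxy-3-methylhex-5-en-2-one; 11 (2E)-4-bromo-1,1-diethoxy-3-methylbut-2-ene
Product: 14 (2E,7R)-7-hydroxy-3,7-dimethyl-6-oxodeca-2,9-dienal, via dilithium dianion 12 (not isolated), via keto acetal 13 (not isolated)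
Conditions: LiN(iPr)2 (2.2 equiv), THF, −78 °C; 11, −78 → −20 °C; then 1 M HCl, THF, 0 °C
Reagents that add atoms: water, O
Why: Enolate alkylation: the ketone can enolise only towards its methyl group, the alkoxide–enolate dianion is C-alkylated by the allylic bromide (C2–C3 bond), and acid work-up hydrolyses the labile enal acetal.

Step 7
Reactants: 14 (2E,7R)-7-hydroxy-3,7-dimethyl-6-oxodeca-2,9-dienal; 15 3-chloroprop-1-yne
Product: 17 (4R,5E,10R)-1-chloro-4,10-dihydroxy-6,10-dimethyltrideca-5,12-dien-2-yn-9-one, via methylzinc alkynylide 16 (not isolated)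
Conditions: Me2Zn (4 equiv), 15 (3 equiv), (S,S)-ProPhenol (20 mol %), Ph3P=O (40 mol %), toluene, 4 °C; aq. NH4Cl
Reagents that add atoms: none
Why: Zinc–ProPhenol catalysed enantioselective alkynylation: the alkynylzinc adds only to the aldehyde and the ligand controls the face, setting C6 (R at this stage); the (S,S) ligand is assumed to give this sense and the product is checked by Mosher analysis.

Step 8
Reactants: 17 (4R,5E,10R)-1-chloro-4,10-dihydroxy-6,10-dimethyltrideca-5,12-dien-2-yn-9-one
Product: 18 (4R)-1-[(2R,3R)-3-[(1S)-4-chloro-1-hydroxybut-2-yn-1-yl]-2-methyloxiran-2-yl]-4-hydroxy-4-methylhept-6-en-3-one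
Conditions: mCPBA (1.1 equiv), NaHCO3, CH2Cl2, 0 °C
Reagents that add atoms: 3-chloroperoxybenzoic acid (mCPBA), OOC(=O)c1cccc(Cl)c1
Why: Hydroxyl-directed (Henbest) epoxidation under A(1,3) control by the cis methyl group gives the threo epoxy alcohol (4R,5R), and the trisubstituted olefin reacts well before the vinyl group or the alkyne.

Step 9
Reactants: 18 (4R)-1-[(2R,3R)-3-[(1S)-4-chloro-1-hydroxybut-2-yn-1-yl]-2-methyloxiran-2-yl]-4-hydroxy-4-methylhept-6-en-3-one
Product: 19 (4R)-1-[(2R,3R)-3-[(1S)-4-chloro-1-(triethylsilyloxy)but-2-yn-1-yl]-2-methyloxiran-2-yl]-4-hydroxy-4-methylhept-6-en-3-one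
Conditions: Et3SiOTf (1.05 equiv), 2,6-lutidine, CH2Cl2, −78 °C
Reagents that add atoms: triethylsilyl trifluoromethanesulfonate, CC[Si](CC)(CC)OS(=O)(=O)C(F)(F)F
Why: Silyl ether formation is selective for the secondary hydroxyl at −78 °C because the tertiary α-keto hydroxyl is too hindered.

Step 10
Reactants: 19 (4R)-1-[(2R,3R)-3-[(1S)-4-chloro-1-(triethylsilyloxy)but-2-yn-1-yl]-2-methyloxiran-2-yl]-4-hydroxy-4-methylhept-6-en-3-one
Product: 21 (3R)-6-[(2R,3R)-3-[(1S)-4-chloro-1-(triethylsilyloxy)but-2-yn-1-yl]-2-methyloxiran-2-yl]-3-hydroxy-3-methyl-4-oxohexanal, via secondary ozonide 20 (not isolated)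
Conditions: O3, CH2Cl2, −78 °C (Sudan red end point); then Me2S, −78 °C → rt
Reagents that add atoms: ozone, [O-][O+]=O
Why: Ozonolysis cleaves the only remaining olefin (the alkyne reacts much more slowly) and reductive work-up gives the C8 aldehyde.

Step 11
Reactants: 21 (3R)-6-[(2R,3R)-3-[(1S)-4-chloro-1-(triethylsilyloxy)but-2-yn-1-yl]-2-methyloxiran-2-yl]-3-hydroxy-3-methyl-4-oxohexanal
Product: 24 (4R,5R,6S,8S,10R)-4,5-epoxy-8,10-dihydroxy-4,10-dimethyl-6-(triethylsilyloxy)-7-vinylidenecyclodecan-1-one, via propargylic iodide 22 (not isolated), via propargylindium diiodide 23 (not isolated)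
Conditions: In powder (3 equiv), NaI (3 equiv), DMF–H2O 9:1, 25 °C, syringe-pump addition to 0.003 M
Reagents that add atoms: none
Why: Intramolecular indium Barbier propargylation: the substituted propargylindium adds through SE2′ at C7 to give the allenyl carbinol and close the ten-membered ring, and an indium chelate between the aldehyde and the C10 hydroxyl delivers C7 from the tether side to give 8S.

Step 12
Reactants: 24 (4R,5R,6S,8S,10R)-4,5-epoxy-8,10-dihydroxy-4,10-dimethyl-6-(triethylsilyloxy)-7-vinylidenecyclodecan-1-one; 25 tigloyl chloride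
Product: 26 (4R,5R,6S,8S,10R)-4,5-epoxy-10-hydroxy-4,10-dimethyl-8-[(2E)-2-methylbut-2-enoyloxy]-6-(triethylsilyloxy)-7-vinylidenecyclodecan-1-one
Conditions: pyridine, DMAP (cat.), CH2Cl2, 0 °C → rt
Reagents that add atoms: none
Why: DMAP-catalysed acylation esterifies the only secondary hydroxyl with retention at C8, and the tertiary hydroxyl does not react.

Step 13
Reactants: 26 (4R,5R,6S,8S,10R)-4,5-epoxy-10-hydroxy-4,10-dimethyl-8-[(2E)-2-methylbut-2-enoyloxy]-6-(triethylsilyloxy)-7-vinylidenecyclodecan-1-one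
Product: 27 (4R,5R,6S,8S,10R)-4,5-epoxy-6,10-dihydroxy-4,10-dimethyl-8-[(2E)-2-methylbut-2-enoyloxy]-7-vinylidenecyclodecan-1-one
Conditions: HF·pyridine, pyridine, THF, 0 °C
Reagents that add atoms: none
Why: Buffered fluoride desilylation frees the C6 hydroxyl without opening the epoxide or cleaving the tiglate.

Step 14
Reactants: 27 (4R,5R,6S,8S,10R)-4,5-epoxy-6,10-dihydroxy-4,10-dimethyl-8-[(2E)-2-methylbut-2-enoyloxy]-7-vinylidenecyclodecan-1-one
Product: 29 CNP0281419.1, (4R,5R,6R,7S,8S,10R)-4,5:7,10-diepoxy-1-oxo-8-[(2E)-2-methylbut-2-enoyloxy]germacr-11(13)-en-12,6-olide, via acylpalladium chloride 28 (not isolated)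
Conditions: PdCl2(MeCN)2 (10 mol %), CuCl2 (2.5 equiv), NaOAc (3 equiv), CO (1 atm), THF, 0 °C → rt
Reagents that add atoms: carbon monoxide, [C-]#[O+]
Why: Proposed new method: divalent palladium activates the allene, the C10 hydroxyl adds anti to C7 in a transannular 5-exo closure (only the cis-bridged ether is geometrically possible, which fixes C7 as S), the vinylpalladium at C11 inserts CO, and the acylpalladium is trapped by the C6 hydroxyl to close the α-methylene-γ-lactone while CuCl2 reoxidises zerovalent palladium; the aprotic solvent leaves lactonisation as the only irreversible exit; the closest known reaction type is the PdCl2/CuCl2 cyclisation–alkoxycarbonylation of γ-hydroxy allenes to 2-(tetrahydrofuran-2-yl)acrylates and the oxycarbonylation–lactonisation of alkene diols.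

## Compound list

1 | (S)-lactic acid | C[C@H](O)C(=O)O | starting material
2 | pivalaldehyde | CC(C)(C)C=O | starting material
3 | (2S,5S)-2-tert-butyl-5-methyl-1,3-dioxolan-4-one | C[C@@H]1O[C@H](C(C)(C)C)OC1=O | intermediate
4 | allyl bromide | C=CCBr | starting material
5 | lithium enolate of 3 | CC1=C(O[Li])O[C@@H](C(C)(C)C)O1 | intermediate
6 | (2S,5R)-2-tert-butyl-5-methyl-5-(prop-2-en-1-yl)-1,3-dioxolan-4-one | C=CC[C@@]1(C)O[C@H](C(C)(C)C)OC1=O | intermediate
7 | lithium hemiketal alkoxide from 6 and MeLi | C=CC[C@@]1(C)O[C@H](C(C)(C)C)OC1(C)O[Li] | intermediate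
8 | (3R)-3-hydroxy-3-methylhex-5-en-2-one | CC(=O)[C@](C)(O)CC=C | intermediate
9 | 1,1-diethoxy-3-methylbut-2-ene (prenal diethyl acetal) | CCOC(OCC)C=C(C)C | starting material
10 | (2E)-4,4-diethoxy-2-methylbut-2-en-1-ol | CCOC(OCC)/C=C(\C)CO | intermediate
11 | (2E)-4-bromo-1,1-diethoxy-3-methylbut-2-ene | CCOC(OCC)/C=C(\C)CBr | intermediate
12 | dilithium alkoxide–enolate of 8 | C=C(O[Li])[C@](C)(O[Li])CC=C | intermediate
13 | (4R,8E)-10,10-diethoxy-4-hydroxy-4,8-dimethyldeca-1,8-dien-5-one | CCOC(OCC)/C=C(\C)CCC(=O)[C@](C)(O)CC=C | intermediate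
14 | (2E,7R)-7-hydroxy-3,7-dimethyl-6-oxodeca-2,9-dienal | O=C/C=C(\C)CCC(=O)[C@](C)(O)CC=C | intermediate
15 | 3-chloroprop-1-yne | C#CCCl | starting material
16 | methyl(3-chloroprop-1-yn-1-yl)zinc | C[Zn]C#CCCl | intermediate
17 | (4R,5E,10R)-1-chloro-4,10-dihydroxy-6,10-dimethyltrideca-5,12-dien-2-yn-9-one | ClCC#C[C@H](O)/C=C(\C)CCC(=O)[C@](C)(O)CC=C | intermediate
18 | (4R)-1-[(2R,3R)-3-[(1S)-4-chloro-1-hydroxybut-2-yn-1-yl]-2-methyloxiran-2-yl]-4-hydroxy-4-methylhept-6-en-3-one | ClCC#C[C@H](O)[C@H]1O[C@]1(C)CCC(=O)[C@](C)(O)CC=C | intermediate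
19 | triethylsilyl ether of 18 at the secondary hydroxyl | ClCC#C[C@H](O[Si](CC)(CC)CC)[C@H]1O[C@]1(C)CCC(=O)[C@](C)(O)CC=C | intermediate
20 | secondary ozonide (1,2,4-trioxolane) of 19 | ClCC#C[C@H](O[Si](CC)(CC)CC)[C@H]1O[C@]1(C)CCC(=O)[C@](C)(O)CC1OOCO1 | intermediate
21 | (3R)-6-[(2R,3R)-3-[(1S)-4-chloro-1-(triethylsilyloxy)but-2-yn-1-yl]-2-methyloxiran-2-yl]-3-hydroxy-3-methyl-4-oxohexanal | ClCC#C[C@H](O[Si](CC)(CC)CC)[C@H]1O[C@]1(C)CCC(=O)[C@](C)(O)CC=O | intermediate
22 | propargylic iodide corresponding to 21 | ICC#C[C@H](O[Si](CC)(CC)CC)[C@H]1O[C@]1(C)CCC(=O)[C@](C)(O)CC=O | intermediate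
23 | propargylindium diiodide from 22 | I[In](I)CC#C[C@H](O[Si](CC)(CC)CC)[C@H]1O[C@]1(C)CCC(=O)[C@](C)(O)CC=O | intermediate
24 | (4R,5R,6S,8S,10R)-4,5-epoxy-8,10-dihydroxy-4,10-dimethyl-6-(triethylsilyloxy)-7-vinylidenecyclodecan-1-one | C=C=C1[C@H](O[Si](CC)(CC)CC)[C@H]2O[C@]2(C)CCC(=O)[C@](C)(O)C[C@@H]1O | intermediate
25 | tigloyl chloride, (2E)-2-methylbut-2-enoyl chloride | C/C=C(\C)C(=O)Cl | starting material
26 | (4R,5R,6S,8S,10R)-4,5-epoxy-10-hydroxy-4,10-dimethyl-8-[(2E)-2-methylbut-2-enoyloxy]-6-(triethylsilyloxy)-7-vinylidenecyclodecan-1-one | C=C=C1[C@H](O[Si](CC)(CC)CC)[C@H]2O[C@]2(C)CCC(=O)[C@](C)(O)C[C@@H]1OC(=O)/C(C)=C/C | intermediate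
27 | (4R,5R,6S,8S,10R)-4,5-epoxy-6,10-dihydroxy-4,10-dimethyl-8-[(2E)-2-methylbut-2-enoyloxy]-7-vinylidenecyclodecan-1-one | C=C=C1[C@H](O)[C@H]2O[C@]2(C)CCC(=O)[C@](C)(O)C[C@@H]1OC(=O)/C(C)=C/C | intermediate
28 | acylpalladium chloride (tetrahydrofuran closed, C6 hydroxyl free) | O[C@@H]1[C@H]2O[C@]2(C)CCC(=O)[C@@]2(C)C[C@H](OC(=O)/C(C)=C/C)[C@@]1(O2)C(=C)C(=O)[Pd]Cl | intermediate
29 | CNP0281419.1, (4R,5R,6R,7S,8S,10R)-4,5:7,10-diepoxy-1-oxo-8-[(2E)-2-methylbut-2-enoyloxy]germacr-11(13)-en-12,6-olide | C=C1C(=O)O[C@@H]2[C@H]3O[C@]3(C)CCC(=O)[C@@]3(C)C[C@H](OC(=O)/C(C)=C/C)[C@@]12O3 | target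

## Step count and risks

Total step count: 14. Longest linear sequence: 12 (steps 1–3 and 6–14).

**Step 14 (transannular carbonylative double cyclisation).** The free C6 hydroxyl is an α-allenol and may cyclise 5-endo to a dihydrofuran before the C10 hydroxyl attacks C7. The epoxide and the allenylic tiglate must also survive palladium and copper chlorides. The fallback sets out from 26 and comes back at 29. With the C6 oxygen still silylated, only the C10 hydroxyl can attack: N-iodosuccinimide (MeCN, 0 °C) gives by 5-exo iodoetherification the iodovinyl oxabicycle silyl ether F1. HF·pyridine then gives the iodovinyl oxabicycle alcohol F2. Pd(PPh3)4, CO (1 atm) and Et3N in MeCN at 50 °C close the lactone by a zerovalent-palladium carbonylative lactonisation of the vinyl iodide. This forms the two rings in separate steps.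

**Step 11 (indium ring closure).** The ring may close without the chelate and give mainly the 8R carbinol; Lewis-acidic indium salts may also attack the epoxide. The fallback sets out from 21 and comes back at 26. The cyclisation is run as before and the 8-epi macrocyclic allenol F3 is taken on without trying to enforce chelation. Mitsunobu esterification with tiglic acid (PPh3, diisopropyl azodicarboxylate, toluene, 0 °C) inverts C8 and gives 26 directly, replacing step 12. The stereocentre is then set by SN2 inversion and not by the addition.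

**Step 7 (asymmetric alkynylation with chloropropyne).** The propargylic chloride may not survive the zinc alkynylide conditions, or the enantioselectivity on this enal may be low. The fallback sets out from 14 and comes back at 17. Lithium 3-chloroprop-1-yn-1-ide F4 (from 15 and n-BuLi, THF, −90 °C, 2.2 equiv) adds to the aldehyde to give the C6-epimeric chloro enynols F5. Dess–Martin periodinane gives the alkynyl enone F6. Noyori transfer hydrogenation with the enantiomer of RuCl(p-cymene)(TsDPEN) that delivers 6R (2-propanol, rt) reduces the ynone under catalyst control; the hindered C1 ketone reacts far more slowly.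

Further compounds
F1 | step 14 | iodovinyl oxabicycle silyl ether (tetrahydrofuran closed, C11 iodide, C6 triethylsilyl ether) | CC[Si](CC)(CC)O[C@@H]1[C@H]2O[C@]2(C)CCC(=O)[C@@]2(C)C[C@H](OC(=O)/C(C)=C/C)[C@@]1(O2)C(I)=C
F2 | step 14 | iodovinyl oxabicycle alcohol (C6 hydroxyl free) | O[C@@H]1[C@H]2O[C@]2(C)CCC(=O)[C@@]2(C)C[C@H](OC(=O)/C(C)=C/C)[C@@]1(O2)C(I)=C
F3 | step 11 | 8-epi macrocyclic allenol, (4R,5R,6S,8R,10R) epimer of 24 | C=C=C1[C@H](O[Si](CC)(CC)CC)[C@H]2O[C@]2(C)CCC(=O)[C@](C)(O)C[C@H]1O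
F4 | step 7 | lithium 3-chloroprop-1-yn-1-ide | [Li]C#CCCl
F5 | step 7 | C6-epimeric chloro enynols (17 and its 4-epimer) | ClCC#CC(O)/C=C(\C)CCC(=O)[C@](C)(O)CC=C
F6 | step 7 | alkynyl enone, (5E,10R)-1-chloro-10-hydroxy-6,10-dimethyltrideca-5,12-dien-2-yne-4,9-dione | ClCC#CC(=O)/C=C(\C)CCC(=O)[C@](C)(O)CC=C
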